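**Plan**
1. Retrosynthesis: remove the silyl ethers and the C15 carbonyl; cut C12–C13 while re-forming C8–C9 (reverse anionic oxy-Cope), which turns the ten-membered ring into a cyclohexanone (ring B) with a spiro ring D at C8 and a vinyl carbinol at C9.
2. Then cut ring D (C13=C16 metathesis, two allylations at C8), then C2–C3 of ring A (aldol–Tishchenko), then C5–C4 and C10–C1 (Michael addition/acylation), which leaves (S)-carvone.
3. Forward: ring A is closed on the carvone ring, ring D is spiro-annulated at C8, C9 is vinylated, ring B is expanded to the ten-membered ring, and C15 is oxidised last.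
4. Enabling feature: in ring A the C2 methylene lies between the oxygenated C1 and C3, each flanked by a quaternary carbon (C10, C4). A C1 methyl ketone can therefore enolise only towards C2 and a C3 aldehyde cannot enolise; the trans pair C1–OH (equatorial)/C3–OAc (axial) is what hydride transfer inside an O3 hemiacetal delivers.
5. Stereochemistry: the carvone stereocentre (C7) sets C5, C5 sets C10, and the ring A chair sets C3 and C1. C7 is then erased and reset by reduction; C8 is set by the order of the allylations and passes its chirality to C13 in the [3,3] shift.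

Key step: step 2

Remark: carbons carry ent-kaurane numbers: ring A = C1–C5 and C10 (C20 on C10, C18/C19 on C4); ten-membered ring = C5, C6, C7, C8, C14, C13, C12, C11, C9, C10; ring D = C8, C14, C13, C16(=C17), C15; ring B is the six-membered carvone ring C5–C10 that exists up to step 12; the 1,3-diones 10 and 11 are drawn as diketo tautomers.

**Route**

Step 1
Reactants: 1 (S)-(+)-carvone; 2 2-methyl-1-(trimethylsilyloxy)prop-1-ene
Product: 4 ring B keto aldehyde (C9 ketone; C10 bearing the C20 methyl and the C1 acetyl group; C5 bearing C4(CH3)2–C3HO; C7 isopropenyl; acetyl trans to the C5 side chain; isopropenyl trans to the C5 side chain), via titanium enolate 3 (not isolated)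
Conditions: TiCl4 (1.1 equiv), CH2Cl2, −78 °C; then CH3COCl (1.5 equiv), −78 → −20 °C
Reagents that add atoms: acetyl chloride (CC(=O)Cl)
Why: Mukaiyama–Michael addition to the TiCl4-activated enone should occur at C5 anti to the C7 isopropenyl group, and the trichlorotitanium enolate should then be C-acylated at C10 (titanium-Claisen type) anti to the new C5 substituent, which fixes C5 and the quaternary C10.

Step 2
Reactants: 4 ring B keto aldehyde
Product: 6 ring A anti-1,3-diol monoacetate (trans-fused bicycle; C1–OH equatorial and cis to C20; C3–OAc axial and trans to C20; C9 ketone; C7 isopropenyl), via aldol 5 (not isolated)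
Conditions: LiN(SiMe3)2 (1.05 equiv), THF, −78 → −40 °C; then CH3CHO (8 equiv), SmI2 (0.3 equiv), −40 → −10 °C
Reagents that add atoms: acetaldehyde (CC=O)
Why: LiN(SiMe3)2 deprotonates the C2 methyl of the C1 acetyl group and the enolate adds to the C3 aldehyde through a chair transition state; acetaldehyde then adds to the C3 alkoxide to give a hemiacetal whose C–H is delivered as hydride, in a six-membered transition state held by trivalent samarium, to the C1 carbonyl, leaving the acetyl group on O3 and a free hydroxyl on C1. The closest known reaction types are the aldol–Tishchenko reaction of ketone enolates and the Evans–Tishchenko reduction of β-hydroxy ketones. Ring A closes in the 6-(enolendo)-exo-trig mode and is trans-fused to ring B because the C1 and C4 arms are both equatorial on the ring B chair. C3 is controlled by the lithium-chelated chair (oxygen axial, trans to C20) and by the fact that only the axial C3 aldolate can reach the C1 carbonyl while the equatorial epimer reverts by retro-aldol; C1 is controlled by the intramolecular hydride delivery from O3, which leaves C1–OH equatorial and anti to C3–OAc. The step needs enolisation at C2 despite the C8 methylene of the ring ketone, and hydride transfer to C1 and not to C9: the quaternary C10 and C4 leave C2 as the only enolisable carbon that reaches the aldehyde in a strain-free ring (a C8 enolate would have to close a bicyclo[2.2.2]octane through a boat), and only C1 lies 1,3 to O3.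

Step 3
Reactants: 6 ring A anti-1,3-diol monoacetate
Product: 7 C1 tert-butyldimethylsilyl ether of 6
Conditions: TBSOTf, 2,6-lutidine, CH2Cl2, −78 °C
Reagents that add atoms: tert-butyldimethylsilyl trifluoromethanesulfonate (CC(C)(C)[Si](C)(C)OS(=O)(=O)C(F)(F)F)
Why: Silyl ether formation at the only hydroxyl protects the C1 carbinol, which is β to the C9 ketone, against retro-aldol cleavage in later basic steps and stores the O1/O3 distinction made in step 2.

Step 4
Reactants: 7 C1 silyl ether
Product: 10 ring B 1,3-dione (C7 and C9 ketones), via methoxy hydroperoxide 8 (not isolated), via aminoxyl ether 9 (not isolated)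
Conditions: O3, CH3OH, −78 °C; then FeSO4·7H2O, TEMPO, −78 °C → rt; then 3-chloroperbenzoic acid, CH2Cl2, 0 °C
Reagents that add atoms: TEMPO, (2,2,6,6-tetramethylpiperidin-1-yl)oxyl (CC1(C)CCCC(C)(C)N1[O])
Why: Ozonolysis in methanol gives the α-methoxy hydroperoxide, divalent iron turns it into an alkoxyl radical that loses methyl acetate by β-scission, TEMPO traps the C7 radical, and peracid oxidation of the alkoxyamine with Cope-type elimination should give the C7 ketone (oxodealkenylation), erasing the relay stereocentre once C5 and C10 are fixed.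

Step 5
Reactants: 10 ring B 1,3-dione
Product: 11 C8-allyl 1,3-dione
Conditions: allyl acetate (1.05 equiv), Pd(PPh3)4 (3 mol %), Et3N, THF, 40 °C
Reagents that add atoms: allyl acetate (C=CCOC(C)=O)
Why: Tsuji–Trost C-allylation of the acidic 1,3-dione through a π-allyl palladium complex should take place at the doubly activated C8; no lasting stereocentre forms because 11 is enolised.

Step 6
Reactants: 11 C8-allyl 1,3-dione
Product: 12 C8-quaternary dione (allyl cis to C20; 2-(acetoxymethyl)prop-2-enyl trans to C20)
Conditions: 2-methylidenepropane-1,3-diyl diacetate (3 equiv), Pd(PPh3)4 (5 mol %), Et3N, THF, 50 °C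
Reagents that add atoms: 2-methylidenepropane-1,3-diyl diacetate (C=C(COC(C)=O)COC(C)=O)
Why: The second Tsuji–Trost allylation should occur on the face of the planar dione enolate opposite the axial C20 methyl (1,3-diaxial to C8 in the rigid trans-fused bicycle), which puts the future C15–C16–C17 arm trans and the future C14–C13 arm cis to C20 and so fixes C8.

Step 7
Reactants: 12 C8-quaternary dione
Product: 13 spiro dione (ring D = cyclopentene C8–C14–C13=C16–C15 with CH2OAc on C16; C14 cis to C20)
Conditions: second-generation Grubbs catalyst (5 mol %), CH2Cl2, 40 °C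
Reagents that add atoms: none
Why: Ring-closing metathesis of the allyl and the 2-substituted allyl group should close the five-membered ring D with loss of ethene and without change at any stereocentre.

Step 8
Reactants: 13 spiro dione
Product: 14 C7 alcohol (C7–OH equatorial and cis to C20)
Conditions: NaBH4, CeCl3·7H2O, CH3OH, −78 °C
Reagents that add atoms: none
Why: Luche reduction should take the C7 ketone and spare the C9 ketone flanked by two quaternary carbons; hydride adds axially from the face opposite the axial C14 methylene and gives the equatorial C7 alcohol.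

Step 9
Reactants: 14 C7 alcohol
Product: 15 C7 tert-butyldimethylsilyl ether
Conditions: TBSOTf, 2,6-lutidine, CH2Cl2, −40 °C
Reagents that add atoms: tert-butyldimethylsilyl trifluoromethanesulfonate (CC(C)(C)[Si](C)(C)OS(=O)(=O)C(F)(F)F)
Why: Silyl ether formation under non-basic conditions protects the C7 carbinol and avoids retro-aldol opening of the β-hydroxy ketone.

Step 10
Reactants: 15 C7 silyl ether
Product: 16 spiro diene ketone (ring D: C14=C13 and exocyclic C16=C17)
Conditions: Pd(PPh3)4 (5 mol %), Et3N, 1,4-dioxane, 90 °C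
Reagents that add atoms: none
Why: Ionisation of the allylic acetate to a π-allyl palladium complex and β-hydride elimination from C14, the only hydrogen-bearing carbon next to an allyl terminus, should give the conjugated diene (palladium-catalysed 1,4-elimination).

Step 11
Reactants: 16 spiro diene ketone
Product: 17 C9 vinyl carbinol with free C3–OH (vinyl trans to C14 and to C20; C9–OH cis to C20)
Conditions: CH2=CHMgBr (6 equiv), CeCl3 (6 equiv), THF, −78 → 0 °C
Reagents that add atoms: vinylmagnesium bromide (C=C[Mg]Br)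
Why: Organocerium 1,2-addition to the non-enolisable C9 ketone should come from the face away from the axial C20 methyl and the axial C14, so the vinyl group ends trans to C14, and the excess reagent cleaves the C3 acetate.

Step 12
Reactants: 17 C9 vinyl carbinol
Product: 18 ten-membered ring ketone (bicyclo[7.2.1] core: C9 ketone; C8=C14; C13–H; exocyclic C16=C17; free C3–OH)
Conditions: KH (4 equiv), 18-crown-6, THF, 0 → 66 °C; then aqueous NH4Cl
Reagents that add atoms: none
Why: Anionic oxy-Cope rearrangement of the C9 alkoxide through a twist-boat of ring B (which brings the vinyl group and the C14=C13 bond gauche and relieves the C20/C14 diaxial contact) should break C8–C9 and form C12–C13 on the face of ring D that C9 leaves, so the C8 configuration is transferred to C13 and the bridgehead C8=C14 bond is formed.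

Step 13
Reactants: 18 ten-membered ring ketone
Product: 19 C3 acetate of 18
Conditions: Ac2O, DMAP, Et3N, CH2Cl2, rt
Reagents that add atoms: acetic anhydride (CC(=O)OC(C)=O)
Why: Acylation of the single free hydroxyl, the axial C3–OH that step 2 distinguished from O1, restores the acetate without a selectivity problem.

Step 14
Reactants: 19 C3 acetate
Product: 21 1,7-bis-silyl ether of the target (C15 ketone), via C15 alcohol 20 (not isolated)
Conditions: SeO2 (0.5 equiv), t-BuOOH, CH2Cl2, 0 °C → rt; then MnO2, CH2Cl2, rt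
Reagents that add atoms: tert-butyl hydroperoxide (CC(C)(C)OO)
Why: Allylic oxidation with SeO2 (ene reaction then [2,3] shift) should hydroxylate C15, the only methylene allylic to both ring D alkenes, and MnO2 should oxidise the doubly allylic alcohol to the cross-conjugated dienone.

Step 15
Reactants: 21 1,7-bis-silyl ether
Product: 22 target CNP0223751.1
Conditions: HF·pyridine, pyridine, THF, 0 °C → rt
Reagents that add atoms: none
Why: Fluoride cleavage of both silyl ethers under buffered conditions should leave the acetate, the β-hydroxy ketone and the dienone untouched.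

**Compound list**
1 | (S)-(+)-carvone | CC1=CC[C@@H](CC1=O)C(C)=C | starting material
2 | 2-methyl-1-(trimethylsilyloxy)prop-1-ene | CC(C)=CO[Si](C)(C)C | starting material
3 | trichlorotitanium enolate of the Michael adduct (C9–OTiCl3, C9=C10; C5 side chain anti to C7 isopropenyl) | Cl[Ti](Cl)(Cl)OC1=C(C)[C@@H](C(C)(C)C=O)C[C@H](C(C)=C)C1 | intermediate
4 | ring B keto aldehyde: 2-acetyl-2-methyl-3-(2-methyl-1-oxopropan-2-yl)-5-(prop-1-en-2-yl)cyclohexan-1-one, acetyl and isopropenyl both trans to the C5 side chain | O=C1[C@](C)(C(C)=O)[C@@H](C(C)(C)C=O)C[C@H](C(C)=C)C1 | intermediate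
5 | ring A aldol: trans-fused bicycle, C3–OH axial (trans to C20), C1 and C9 ketones | O=C1C[C@@H](C(C)=C)C[C@@H]2C(C)(C)[C@@H](O)CC(=O)[C@@]12C | intermediate
6 | ring A anti-1,3-diol monoacetate: C1–OH equatorial (cis to C20), C3–OAc axial (trans to C20) | O=C1C[C@@H](C(C)=C)C[C@@H]2C(C)(C)[C@@H](OC(C)=O)C[C@H](O)[C@@]12C | intermediate
7 | C1 tert-butyldimethylsilyl ether of 6 | O=C1C[C@@H](C(C)=C)C[C@@H]2C(C)(C)[C@@H](OC(C)=O)C[C@H](O[Si](C)(C)C(C)(C)C)[C@@]12C | intermediate
8 | α-methoxy hydroperoxide at the former isopropenyl carbon (mixture at that carbon) | O=C1C[C@@H](C(C)(OC)OO)C[C@@H]2C(C)(C)[C@@H](OC(C)=O)C[C@H](O[Si](C)(C)C(C)(C)C)[C@@]12C | intermediate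
9 | C7 (2,2,6,6-tetramethylpiperidin-1-yl)oxy ether (mixture at C7) | O=C1CC(ON3C(C)(C)CCCC3(C)C)C[C@@H]2C(C)(C)[C@@H](OC(C)=O)C[C@H](O[Si](C)(C)C(C)(C)C)[C@@]12C | intermediate
10 | ring B 1,3-dione (C7 and C9 ketones) | O=C1CC(=O)C[C@@H]2C(C)(C)[C@@H](OC(C)=O)C[C@H](O[Si](C)(C)C(C)(C)C)[C@@]12C | intermediate
11 | C8-allyl 1,3-dione (C8 unassigned, enolised) | O=C1C(CC=C)C(=O)C[C@@H]2C(C)(C)[C@@H](OC(C)=O)C[C@H](O[Si](C)(C)C(C)(C)C)[C@@]12C | intermediate
12 | C8-quaternary dione: allyl cis to C20, 2-(acetoxymethyl)prop-2-enyl trans to C20 | O=C1[C@@](CC=C)(CC(=C)COC(C)=O)C(=O)C[C@@H]2C(C)(C)[C@@H](OC(C)=O)C[C@H](O[Si](C)(C)C(C)(C)C)[C@@]12C | intermediate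
13 | spiro dione, ring D cyclopentene (C13=C16) with CH2OAc on C16, C14 cis to C20 | O=C1[C@]3(CC=C(COC(C)=O)C3)C(=O)C[C@@H]2C(C)(C)[C@@H](OC(C)=O)C[C@H](O[Si](C)(C)C(C)(C)C)[C@@]12C | intermediate
14 | C7 alcohol of 13, C7–OH equatorial (cis to C20) | O=C1[C@]3(CC=C(COC(C)=O)C3)[C@H](O)C[C@@H]2C(C)(C)[C@@H](OC(C)=O)C[C@H](O[Si](C)(C)C(C)(C)C)[C@@]12C | intermediate
15 | C7 tert-butyldimethylsilyl ether of 14 | O=C1[C@]3(CC=C(COC(C)=O)C3)[C@H](O[Si](C)(C)C(C)(C)C)C[C@@H]2C(C)(C)[C@@H](OC(C)=O)C[C@H](O[Si](C)(C)C(C)(C)C)[C@@]12C | intermediate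
16 | spiro diene ketone, ring D with C14=C13 and exocyclic C16=C17 | O=C1[C@]3(C=CC(=C)C3)[C@H](O[Si](C)(C)C(C)(C)C)C[C@@H]2C(C)(C)[C@@H](OC(C)=O)C[C@H](O[Si](C)(C)C(C)(C)C)[C@@]12C | intermediate
17 | C9 vinyl carbinol (vinyl trans to C14, C9–OH cis to C20), free C3–OH | O[C@]1(C=C)[C@]3(C=CC(=C)C3)[C@H](O[Si](C)(C)C(C)(C)C)C[C@@H]2C(C)(C)[C@@H](O)C[C@H](O[Si](C)(C)C(C)(C)C)[C@@]12C | intermediate
18 | ten-membered ring ketone (bicyclo[7.2.1] core), C8=C14, exocyclic C16=C17, free C3–OH, C1 and C7 silyl ethers | C=C1CC2=C[C@H]1CCC(=O)[C@@]1(C)[C@H](C[C@H]2O[Si](C)(C)C(C)(C)C)C(C)(C)[C@@H](O)C[C@@H]1O[Si](C)(C)C(C)(C)C | intermediate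
19 | C3 acetate of 18 | C=C1CC2=C[C@H]1CCC(=O)[C@@]1(C)[C@H](C[C@H]2O[Si](C)(C)C(C)(C)C)C(C)(C)[C@@H](OC(C)=O)C[C@@H]1O[Si](C)(C)C(C)(C)C | intermediate
20 | C15 alcohol of 19 (mixture at C15) | C=C1C(O)C2=C[C@H]1CCC(=O)[C@@]1(C)[C@H](C[C@H]2O[Si](C)(C)C(C)(C)C)C(C)(C)[C@@H](OC(C)=O)C[C@@H]1O[Si](C)(C)C(C)(C)C | intermediate
21 | 1,7-bis(tert-butyldimethylsilyl) ether of the target | C=C1C(=O)C2=C[C@H]1CCC(=O)[C@@]1(C)[C@H](C[C@H]2O[Si](C)(C)C(C)(C)C)C(C)(C)[C@@H](OC(C)=O)C[C@@H]1O[Si](C)(C)C(C)(C)C | intermediate
22 | CNP0223751.1 | C=C1C(=O)C2=C[C@H]1CCC(=O)[C@@]1(C)[C@H](C[C@H]2O)C(C)(C)[C@@H](OC(C)=O)C[C@@H]1O | target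

**Totals:** total step count 15; longest linear sequence 15 steps (1 to 22).

**Steps most likely to fail**

Step 12 (ring expansion). The [3,3] shift may be outrun by heterolytic cleavage of C8–C9 to a vinyl ketone and a pentadienyl anion that recombines without control at C13, or it may stall if ring B does not reach the twist-boat. The fallback sets out from 16 and comes back at 18. Methanolysis of the C3 acetate (K2CO3, CH3OH) would give the hydroxy ketone F3. A Corey–Chaykovsky reaction with dimethylsulfoxonium methylide ((CH3)3S(O)I, NaH, DMSO), which adds reversibly, should give the spiro epoxide F4 with the new CH2 equatorial. Excess dimethylsulfonium methylide ((CH3)3SI, n-BuLi, THF) would open and homologate the epoxide to the C9-epimeric vinyl carbinol F5, in which the vinyl group and C14 are gauche in the ground-state chair. KH with 18-crown-6 would then give 18.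

Step 2 (key step). Enolisation at C8 followed by addition to acetaldehyde, slow hydride transfer from a congested hemiacetal, or retro-aldol opening of the product alkoxide may erode the cascade. The fallback sets out from 4 and comes back at 7. The aldol 5 would be isolated after LiN(SiMe3)2 and a cold quench. Hydroxyl-directed anti reduction of the C1 ketone with one equivalent of Me4NBH(OAc)3 (Saksena–Evans reduction) would give the anti-diol F1. Silylation of the less hindered equatorial C1–OH (TBSCl, imidazole) would give the mono-silyl ether F2, and acetylation of the axial C3–OH (Ac2O, DMAP) would give 7.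

Step 14 (allylic oxidation). Hydrogen abstraction at the C13 bridgehead or at C7, allylic transposition, or oxidation next to the C9 ketone may compete. The fallback sets out from 16 and comes back at 20. At the spiro stage C15 is the only allylic methylene, so SeO2/t-BuOOH should give the C15 alcohol F6. Triethylsilylation (Et3SiOTf, 2,6-lutidine) would give the silyl ether F7; CH2=CHMgBr/CeCl3 the vinyl carbinol F8; KH/18-crown-6 the ring-expanded ketone F9; and Ac2O/DMAP the acetate F10. Pyridinium p-toluenesulfonate in CH3OH would then remove only the triethylsilyl group to give 20, which MnO2 oxidises to 21.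

**Further compounds**
F1 | step 2 | ring A anti-1,3-diol (C1–OH equatorial, C3–OH axial) | O=C1C[C@@H](C(C)=C)C[C@@H]2C(C)(C)[C@@H](O)C[C@H](O)[C@@]12C
F2 | step 2 | C1 tert-butyldimethylsilyl ether with free C3–OH | O=C1C[C@@H](C(C)=C)C[C@@H]2C(C)(C)[C@@H](O)C[C@H](O[Si](C)(C)C(C)(C)C)[C@@]12C
F3 | step 12 | spiro diene ketone with free C3–OH | O=C1[C@]3(C=CC(=C)C3)[C@H](O[Si](C)(C)C(C)(C)C)C[C@@H]2C(C)(C)[C@@H](O)C[C@H](O[Si](C)(C)C(C)(C)C)[C@@]12C
F4 | step 12 | C9 spiro epoxide (oxygen trans to C20, CH2 equatorial) | C1O[C@]14[C@]3(C=CC(=C)C3)[C@H](O[Si](C)(C)C(C)(C)C)C[C@@H]2C(C)(C)[C@@H](O)C[C@H](O[Si](C)(C)C(C)(C)C)[C@@]42C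
F5 | step 12 | C9-epimeric vinyl carbinol (vinyl cis to C14 and C20) | O[C@@]1(C=C)[C@]3(C=CC(=C)C3)[C@H](O[Si](C)(C)C(C)(C)C)C[C@@H]2C(C)(C)[C@@H](O)C[C@H](O[Si](C)(C)C(C)(C)C)[C@@]12C
F6 | step 14 | C15 alcohol of 16 (mixture at C15) | O=C1[C@]3(C=CC(=C)C3O)[C@H](O[Si](C)(C)C(C)(C)C)C[C@@H]2C(C)(C)[C@@H](OC(C)=O)C[C@H](O[Si](C)(C)C(C)(C)C)[C@@]12C
F7 | step 14 | C15 triethylsilyl ether of F6 | O=C1[C@]3(C=CC(=C)C3O[Si](CC)(CC)CC)[C@H](O[Si](C)(C)C(C)(C)C)C[C@@H]2C(C)(C)[C@@H](OC(C)=O)C[C@H](O[Si](C)(C)C(C)(C)C)[C@@]12C
F8 | step 14 | C9 vinyl carbinol with C15 triethylsilyl ether and free C3–OH | O[C@]1(C=C)[C@]3(C=CC(=C)C3O[Si](CC)(CC)CC)[C@H](O[Si](C)(C)C(C)(C)C)C[C@@H]2C(C)(C)[C@@H](O)C[C@H](O[Si](C)(C)C(C)(C)C)[C@@]12C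
F9 | step 14 | ring-expanded ketone with C15 triethylsilyl ether and free C3–OH | C=C1C(O[Si](CC)(CC)CC)C2=C[C@H]1CCC(=O)[C@@]1(C)[C@H](C[C@H]2O[Si](C)(C)C(C)(C)C)C(C)(C)[C@@H](O)C[C@@H]1O[Si](C)(C)C(C)(C)C
F10 | step 14 | C3 acetate of F9 | C=C1C(O[Si](CC)(CC)CC)C2=C[C@H]1CCC(=O)[C@@]1(C)[C@H](C[C@H]2O[Si](C)(C)C(C)(C)C)C(C)(C)[C@@H](OC(C)=O)C[C@@H]1O[Si](C)(C)C(C)(C)C
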